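Its constants are invented; the flask was simulated.

The constants go a fair way towards the quick number requested, and against the hunch that salt charged twice over doubles the rate.

substrate 0.20 M; salt in the second phase 0.220 M; spent carrier 2.0 mM; volume of the second phase over the first 2.0

    substrate + fresh carrier → product + spent carrier (k1 = 39 /M/min)
    2 fresh carrier → spent catalyst (k2 = 48 /M/min)
    spent carrier + salt in the second phase ⇌ fresh carrier + spent salt in the second phase (K3 = 0.58, k3 = 160 /M/min)
    fresh carrier ⇌ dormant form (K4 = 4.1, k4 = 0.028 /min)

- where a step has two of a species, its rate is k times that concentration squared, and two are used at each turn
- in the second phase: salt in the second phase, spent salt in the second phase; everything else is in the first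
- charges count per volume of the first phase; a concentration in a rate is the amount of a species over the volume of its own phase; every rate counts per litre of the first phase
- a form made of two catalysts counts as two
- charge of substrate (flask): 0.20 M

- the form that holds most of the catalyst when 30 % of the substrate are converted (fresh carrier / spent carrier / spent catalyst / dormant form)
- its share of the catalyst then
- apparent order in spent carrier when 30 % of the substrate are converted (percent change of the rate of making product for one percent more spent carrier charged)
- factor on the rate of making product when 30 % of the substrate are converted if salt in the second phase is charged twice over

Substrate is the limiting reagent, its charge of 0.20 M standing below the 0.220 M of salt. Each turn of the carrier round costs one salt per substrate, so at 30 % conversion the salt stands near 72.7 % of its charge, with the small catalyst charge neglected.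

With substrate as charged, a fresh carrier turns at 7.80 /min, faster than the 0.192 /min at which the loss in pairs would take it with the whole catalyst fresh, so the round is reckoned as balanced. A spent carrier goes forward at 17.6 /min with salt as charged, and a fresh carrier goes back at 30.3 /min with the whole salt charge spent. Each rate scales with its fraction of the charge. The balance starts at 0.443 and reaches 1.07 at 30 % conversion: this is the split ratio, spent carrier over fresh carrier in the balanced round, equal to the substrate-fraction and spent-salt-fraction rates of fresh carrier over the salt-fraction rate of spent carrier.

For the flask with salt charged twice over, the same ratio gives 0.452 at 30 % conversion. The fresh share of the working catalyst goes from 48.3 % in the first flask to 68.9 % in the flask with salt charged twice over. With equal working catalyst the rate would grow by that ratio of shares, and since the larger fresh share also loses more in pairs, this reckoning puts the factor below 1.43, which is less than a doubling. The ratio says nothing of how much catalyst has left the round, so this reckoning stops here.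

The forecast, whose grounds open with “Treat the carrier cycle as fast”, names spent catalyst at 37 % of the catalyst, an order of 1.17 in spent carrier and a factor of 1.21. Its split ratio reads 1.10 against 1.07 here.

At 30 % conversion this flask gives spent catalyst as the largest form, at 36.9 % of the catalyst and outside the working round, with order 1.2 in spent carrier; the flask with salt charged twice over gives a factor of 1.22 on the rate at that conversion, below the reckoned bound. At 1.00 h this flask makes fresh carrier and uses it up at a ratio of 0.997, each step taken net, with substrate at 44 % and salt at 48 % of their charges. The split ratio on those fractions comes to 2.27, and this flask then holds spent carrier over fresh carrier at 2.25.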